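## Retrosynthetic overview

- The last operation is a single hydrogenolysis that removes six O-benzyl groups and two bromine caps from the fully assembled chroman ester. Rings A (phloroglucinol), B (pyrogallol) and D (benzoate) are bought as arenes, so ring C (the dihydropyran) is the only ring built.
- Ring C is opened by a retro-oxa-[4+2] across C4–C3 and O1–C2. The heterodiene is the o-quinone methide of ring A (O1=C8a–C4a=C4H2). The dienophile is a (Z)-enol ester ArCH=CH–OC(O)Ar' that already carries ring B, C2, C3 and the 4-oxybenzoate.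
- Enabling feature: O1 and the unsubstituted C4 methylene sit on the adjacent carbons C8a and C4a of ring A, which makes ring A a latent o-quinone methide. The cis C2-aryl/C3-acyloxy pair of ring C is the imprint of a (Z)-β-acyloxystyrene taken up suprafacially, and the para oxygen of ring B directs O1 to C2.
- The enol ester comes from 3,4,5-tris(benzyloxy)phenylacetylene and 4-(benzyloxy)benzoic acid by Z-selective anti-Markovnikov addition. The quinone methide comes from a salicyl alcohol capped with bromine at C6 and C8, made in three steps from 2,4,6-trihydroxybenzaldehyde.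

Key step: step 7

Remark: flavan numbering is used throughout (O1, C2, C3, C4, C4a, C5 to C8, C8a).

Assumption: the catalyst enantiomer in step 7 is chosen to deliver the (2R,3R) adduct, and the sense of induction must be confirmed. Both enantiomers of the catalyst are equally available.

## Route

Step 1
Reactants: 1 2,4,6-trihydroxybenzaldehyde
Product: 2 4,6-bis(benzyloxy)-2-hydroxybenzaldehyde
Conditions: BnBr (2.05 equiv), K2CO3 (2.1 equiv), DMF, 0 °C to rt
Reagents that add atoms: benzyl bromide, BrCc1ccccc1
Why: Williamson etherification, in which the 4-OH and one of the two equivalent ortho OH groups are alkylated while the remaining ortho OH is held in a hydrogen bond to the formyl oxygen and is the least nucleophilic site.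

Step 2
Reactants: 2 4,6-bis(benzyloxy)-2-hydroxybenzaldehyde
Product: 3 4,6-bis(benzyloxy)-3,5-dibromo-2-hydroxybenzaldehyde
Conditions: NBS (2.1 equiv), CH2Cl2, 0 °C to rt, dark
Reagents that add atoms: N-bromosuccinimide, O=C1CCC(=O)N1Br
Why: Electrophilic aromatic bromination, in which C3 and C5 are the only free ring positions and each lies ortho or para to all three oxygen donors, so both are filled while the benzylic CH2 groups stay untouched under ionic conditions.

Step 3
Reactants: 3 4,6-bis(benzyloxy)-3,5-dibromo-2-hydroxybenzaldehyde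
Product: 4 3,5-bis(benzyloxy)-2,4-dibromo-6-(hydroxymethyl)phenol
Conditions: NaBH4 (1.0 equiv), THF/EtOH, −10 °C; pH 7 phosphate buffer; product kept cold and used promptly
Reagents that add atoms: none
Why: Hydride 1,2-reduction of the aldehyde, to which aryl bromides and benzyl ethers are inert, with low temperature and a neutral quench to keep the salicyl alcohol from losing water too early.

Step 4
Reactants: 5 3,4,5-trihydroxybenzaldehyde
Product: 6 3,4,5-tris(benzyloxy)benzaldehyde
Conditions: BnBr (3.3 equiv), K2CO3 (3.5 equiv), DMF, 60 °C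
Reagents that add atoms: benzyl bromide, BrCc1ccccc1
Why: Exhaustive Williamson etherification of the three phenols, with the non-enolisable aldehyde inert to K2CO3.

Step 5
Reactants: 6 3,4,5-tris(benzyloxy)benzaldehyde
Product: 7 1,2,3-tris(benzyloxy)-5-ethynylbenzene
Conditions: Ohira–Bestmann reagent (1.3 equiv), K2CO3 (2 equiv), MeOH/THF, rt
Reagents that add atoms: dimethyl (1-diazo-2-oxopropyl)phosphonate (Ohira–Bestmann reagent), COP(=O)(OC)C(=[N+]=[N-])C(C)=O
Why: Seyferth–Gilbert homologation in the Ohira–Bestmann variant, which turns a non-enolisable aryl aldehyde into the terminal alkyne under mild base that leaves the benzyl ethers alone.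

Step 6
Reactants: 7 1,2,3-tris(benzyloxy)-5-ethynylbenzene; 8 4-(benzyloxy)benzoic acid
Product: 9 (Z)-2-[3,4,5-tris(benzyloxy)phenyl]ethenyl 4-(benzyloxy)benzoate
Conditions: [RuCl2(p-cymene)]2 (1 mol %), P(4-ClC6H4)3 (3 mol %), DMAP (4 mol %), toluene, 60 °C
Reagents that add atoms: none
Why: Ruthenium-catalysed anti-Markovnikov addition of a carboxylic acid to a terminal alkyne, in which the electron-poor triarylphosphine and DMAP deliver the carboxylate to the terminal carbon so that the (Z)-enol ester should be the main isomer, fixing the alkene geometry that later becomes the 2,3-cis relationship.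

Step 7
Reactants: 4 3,5-bis(benzyloxy)-2,4-dibromo-6-(hydroxymethyl)phenol; 9 (Z)-2-[3,4,5-tris(benzyloxy)phenyl]ethenyl 4-(benzyloxy)benzoate
Product: 11 (2R,3R)-5,7-bis(benzyloxy)-6,8-dibromo-2-[3,4,5-tris(benzyloxy)phenyl]-3,4-dihydro-2H-chromen-3-yl 4-(benzyloxy)benzoate, via o-quinone methide 10 (not isolated)
Conditions: 3,3'-bis(2,4,6-triisopropylphenyl)-BINOL N-triflylphosphoramide (10 mol %; enantiomer chosen for (2R,3R)-11), 5 Å MS, toluene, −20 °C; 4 (1.5 equiv) added by syringe pump over 12 h to 9 (1.0 equiv)
Reagents that add atoms: none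
Why: Proposed new method: the chiral acid dehydrates 4 to the hydrogen-bonded o-quinone methide 10, whose exocyclic CH2 (future C4) is attacked by the acyloxy-bearing alkene carbon of 9 (future C3) while its carbonyl oxygen (future O1) closes on the benzylic alkene carbon (future C2), a concerted but asynchronous inverse-electron-demand oxa-[4+2] cycloaddition driven by rearomatisation of ring A. The closest known reaction type is the chiral phosphoric acid or N-triflylphosphoramide catalysed [4+2] cycloaddition of o-quinone methides, made in the flask from o-hydroxybenzyl alcohols, with styrenes that offer the catalyst no hydrogen-bond handle; new here are the unsubstituted methide carbon and the (Z)-β-acyloxy substituent on the styrene. Ring C is closed by intermolecular [4+2] cycloaddition (four atoms O1, C8a, C4a, C4 from 10 and two atoms C3, C2 from 9), and in the stepwise limit the O1–C2 closure would be a favoured 6-exo-trig capture of the cation stabilised by ring B. C2 and C3 are set relative to each other by suprafacial addition to the (Z)-alkene, so that aryl and acyloxy stay cis, and the benzoate carbonyl, which can reach the developing C2 cation only from the face away from 10, should hinder C2–C3 rotation before O1 closes. The absolute configuration of both centres is set by the catalyst anion held at O1, which leaves one face of 10 open, together with the exo approach favoured by the out-of-plane 5-benzyloxy group and the 8-bromine (C4 is not stereogenic, so diene-face and endo/exo selection both show up as enantioselectivity). The step needs regioselectivity, secured by the para benzyloxy group of ring B, which stabilises charge at C2 far better than the weakly donating acyloxy oxygen could at C3, and chemoselectivity against Friedel–Crafts self-alkylation of ring A, secured by the bromine caps at C6 and C8, slow addition of 4 and sieves that take up the water.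

Step 8
Reactants: 11 (2R,3R)-5,7-bis(benzyloxy)-6,8-dibromo-2-[3,4,5-tris(benzyloxy)phenyl]-3,4-dihydro-2H-chromen-3-yl 4-(benzyloxy)benzoate
Product: 12 epigallocatechin 3-O-(4-hydroxybenzoate), (2R,3R)-5,7-dihydroxy-2-(3,4,5-trihydroxyphenyl)-3,4-dihydro-2H-chromen-3-yl 4-hydroxybenzoate
Conditions: H2 (1 atm), Pd(OH)2/C, NaOAc (2.2 equiv), THF/MeOH, rt; filtration under argon
Reagents that add atoms: none
Why: Catalytic hydrogenolysis cleaves the six O-benzyl bonds and the two aryl C–Br bonds in one operation with NaOAc taking up HBr, while the secondary benzoate, the C2–O1 bond and both stereocentres should stay untouched, as is usual for perbenzylated flavan-3-ol esters.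

## Compound list

1 | 2,4,6-trihydroxybenzaldehyde | O=Cc1c(O)cc(O)cc1O | starting material
2 | 4,6-bis(benzyloxy)-2-hydroxybenzaldehyde | O=Cc1c(O)cc(OCc2ccccc2)cc1OCc1ccccc1 | intermediate
3 | 4,6-bis(benzyloxy)-3,5-dibromo-2-hydroxybenzaldehyde | O=Cc1c(O)c(Br)c(OCc2ccccc2)c(Br)c1OCc1ccccc1 | intermediate
4 | 3,5-bis(benzyloxy)-2,4-dibromo-6-(hydroxymethyl)phenol | OCc1c(O)c(Br)c(OCc2ccccc2)c(Br)c1OCc1ccccc1 | intermediate
5 | 3,4,5-trihydroxybenzaldehyde | O=Cc1cc(O)c(O)c(O)c1 | starting material
6 | 3,4,5-tris(benzyloxy)benzaldehyde | O=Cc1cc(OCc2ccccc2)c(OCc2ccccc2)c(OCc2ccccc2)c1 | intermediate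
7 | 1,2,3-tris(benzyloxy)-5-ethynylbenzene | C#Cc1cc(OCc2ccccc2)c(OCc2ccccc2)c(OCc2ccccc2)c1 | intermediate
8 | 4-(benzyloxy)benzoic acid | O=C(O)c1ccc(OCc2ccccc2)cc1 | starting material
9 | (Z)-2-[3,4,5-tris(benzyloxy)phenyl]ethenyl 4-(benzyloxy)benzoate | O=C(O/C=C\c1cc(OCc2ccccc2)c(OCc2ccccc2)c(OCc2ccccc2)c1)c1ccc(OCc2ccccc2)cc1 | intermediate
10 | 3,5-bis(benzyloxy)-2,4-dibromo-6-methylidenecyclohexa-2,4-dien-1-one (o-quinone methide, not isolated) | C=C1C(=O)C(Br)=C(OCc2ccccc2)C(Br)=C1OCc1ccccc1 | intermediate
11 | (2R,3R)-5,7-bis(benzyloxy)-6,8-dibromo-2-[3,4,5-tris(benzyloxy)phenyl]-3,4-dihydro-2H-chromen-3-yl 4-(benzyloxy)benzoate | O=C(O[C@@H]1Cc2c(OCc3ccccc3)c(Br)c(OCc3ccccc3)c(Br)c2O[C@@H]1c1cc(OCc2ccccc2)c(OCc2ccccc2)c(OCc2ccccc2)c1)c1ccc(OCc2ccccc2)cc1 | intermediate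
12 | epigallocatechin 3-O-(4-hydroxybenzoate), (2R,3R) | O=C(O[C@@H]1Cc2c(O)cc(O)cc2O[C@@H]1c1cc(O)c(O)c(O)c1)c1ccc(O)cc1 | target

## Step count

Total step count: 8.
Longest linear sequence: 5 steps (steps 1, 2, 3, 7, 8 or steps 4, 5, 6, 7, 8).

## Steps most likely to fail

**1. Step 7 (bears the label "Proposed new method:").**

What may go wrong:
- The doubly substituted, acyloxy-bearing alkene may be too weak a nucleophile, so the quinone methide is consumed by self-dimerisation or by O-alkylation of its own precursor.
- Acyl transfer from the enol ester to the free hydroxyl groups of the precursor may compete.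
- Enantiofacial discrimination may be poor, because diene-face and endo/exo selection must both be high.
- A stepwise course with C2–C3 rotation would erode the cis relationship.

Fallback: known chemistry that still makes the same two bonds in one operation, but with C4 at the aldehyde oxidation level and a formyl group as temporary activator at C3. It sets out from 6, with 3 and 8 as partners, and comes back at 11.
- Wittig reaction of 6 with Ph3P=CHCHO in toluene at 80 °C gives (E)-3-[3,4,5-tris(benzyloxy)phenyl]prop-2-enal F1.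
- Domino oxa-Michael/aldol condensation of salicylaldehyde 3 with F1 uses iminium–enamine catalysis by (S)-diphenylprolinol trimethylsilyl ether and 2-nitrobenzoic acid in toluene. It gives (2R)-5,7-bis(benzyloxy)-6,8-dibromo-2-[3,4,5-tris(benzyloxy)phenyl]-2H-chromene-3-carbaldehyde F2, with C2 set by the shielded face of the iminium ion.
- Baeyer–Villiger oxidation of the enal with mCPBA and NaHCO3 in CH2Cl2 gives (2R)-5,7-bis(benzyloxy)-6,8-dibromo-2-[3,4,5-tris(benzyloxy)phenyl]-2H-chromen-3-yl formate F3.
- Brief methanolysis with KHCO3 in MeOH at 0 °C gives (2R)-5,7-bis(benzyloxy)-6,8-dibromo-2-[3,4,5-tris(benzyloxy)phenyl]chroman-3-one F4, which is used at once to protect C2 from enolisation.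
- LiBH(s-Bu)3 in THF at −78 °C delivers hydride anti to the C2 aryl group and gives (2R,3R)-5,7-bis(benzyloxy)-6,8-dibromo-2-[3,4,5-tris(benzyloxy)phenyl]chroman-3-ol F5.
- Steglich-type esterification of F5 with 8 (EDC·HCl, DMAP, CH2Cl2) gives 11.

**2. Step 6.**

What may go wrong: erosion of the Z geometry, competing Markovnikov addition, or head-to-head dimerisation of the electron-rich aryl alkyne on the ruthenium catalyst.

Fallback: the alkene geometry is fixed first on boron and the C–O bond is made afterwards. It sets out from 7 and comes back at 9.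
- Rhodium-catalysed trans-hydroboration of 7 ([Rh(cod)Cl]2, P(i-Pr)3, Et3N, pinacolborane, cyclohexane, rt) gives 2-{(Z)-2-[3,4,5-tris(benzyloxy)phenyl]ethenyl}-4,4,5,5-tetramethyl-1,3,2-dioxaborolane F6.
- KHF2 in MeOH/H2O converts F6 into potassium (Z)-trifluoro{2-[3,4,5-tris(benzyloxy)phenyl]ethenyl}borate F7.
- Chan–Lam-type oxidative coupling of F7 with acid 8 (CuBr, DMAP, 4 Å MS, O2, CH2Cl2, 40 °C) proceeds with retention of alkene geometry and gives 9.

**3. Step 3.**

What may go wrong: premature loss of the benzylic oxygen at the phenoxide–alkoxyborate stage, followed by a second hydride transfer (over-reduction of the benzylic position), and self-condensation during isolation and storage.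

Fallback: the phenol is masked so that no quinone methide can form during reduction or storage. It sets out from 3 and comes back at 4.
- Silylation of 3 (TBSOTf, 2,6-lutidine, CH2Cl2, 0 °C) gives 4,6-bis(benzyloxy)-3,5-dibromo-2-[(tert-butyldimethylsilyl)oxy]benzaldehyde F8.
- Reduction with i-Bu2AlH in CH2Cl2 at −78 °C gives the storable {4,6-bis(benzyloxy)-3,5-dibromo-2-[(tert-butyldimethylsilyl)oxy]phenyl}methanol F9.
- Desilylation with TBAF buffered by AcOH in THF at 0 °C, just before step 7, releases 4.

## Further compounds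

F1 | step 7 | (E)-3-[3,4,5-tris(benzyloxy)phenyl]prop-2-enal | O=C/C=C/c1cc(OCc2ccccc2)c(OCc2ccccc2)c(OCc2ccccc2)c1
F2 | step 7 | (2R)-5,7-bis(benzyloxy)-6,8-dibromo-2-[3,4,5-tris(benzyloxy)phenyl]-2H-chromene-3-carbaldehyde | O=CC1=Cc2c(OCc3ccccc3)c(Br)c(OCc3ccccc3)c(Br)c2O[C@@H]1c1cc(OCc2ccccc2)c(OCc2ccccc2)c(OCc2ccccc2)c1
F3 | step 7 | (2R)-5,7-bis(benzyloxy)-6,8-dibromo-2-[3,4,5-tris(benzyloxy)phenyl]-2H-chromen-3-yl formate | O=COC1=Cc2c(OCc3ccccc3)c(Br)c(OCc3ccccc3)c(Br)c2O[C@@H]1c1cc(OCc2ccccc2)c(OCc2ccccc2)c(OCc2ccccc2)c1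
F4 | step 7 | (2R)-5,7-bis(benzyloxy)-6,8-dibromo-2-[3,4,5-tris(benzyloxy)phenyl]chroman-3-one | O=C1Cc2c(OCc3ccccc3)c(Br)c(OCc3ccccc3)c(Br)c2O[C@@H]1c1cc(OCc2ccccc2)c(OCc2ccccc2)c(OCc2ccccc2)c1
F5 | step 7 | (2R,3R)-5,7-bis(benzyloxy)-6,8-dibromo-2-[3,4,5-tris(benzyloxy)phenyl]chroman-3-ol | O[C@@H]1Cc2c(OCc3ccccc3)c(Br)c(OCc3ccccc3)c(Br)c2O[C@@H]1c1cc(OCc2ccccc2)c(OCc2ccccc2)c(OCc2ccccc2)c1
F6 | step 6 | 2-{(Z)-2-[3,4,5-tris(benzyloxy)phenyl]ethenyl}-4,4,5,5-tetramethyl-1,3,2-dioxaborolane | CC1(C)OB(/C=C\c2cc(OCc3ccccc3)c(OCc3ccccc3)c(OCc3ccccc3)c2)OC1(C)C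
F7 | step 6 | potassium (Z)-trifluoro{2-[3,4,5-tris(benzyloxy)phenyl]ethenyl}borate | [K+].F[B-](F)(F)/C=C\c1cc(OCc2ccccc2)c(OCc2ccccc2)c(OCc2ccccc2)c1
F8 | step 3 | 4,6-bis(benzyloxy)-3,5-dibromo-2-[(tert-butyldimethylsilyl)oxy]benzaldehyde | O=Cc1c(O[Si](C)(C)C(C)(C)C)c(Br)c(OCc2ccccc2)c(Br)c1OCc1ccccc1
F9 | step 3 | {4,6-bis(benzyloxy)-3,5-dibromo-2-[(tert-butyldimethylsilyl)oxy]phenyl}methanol | OCc1c(O[Si](C)(C)C(C)(C)C)c(Br)c(OCc2ccccc2)c(Br)c1OCc1ccccc1
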